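The key step exploits the fifteen plain CH2 groups (C1–C15, counted from the ester oxygen) that separate the benzoate from the isopropyl terminus. C7 and C8 have no neighbouring handle, so their bond calls for a traceless sp3–sp3 union. Everything rests on a crossed Kolbe electrolysis. 8-[(2,3-Diacetoxybenzoyl)oxy]octanoic acid and 10-methylundecanoic acid each lose CO2 at the anode, and the two unbranched primary radicals combine. One operation gives the whole 16-methylheptadecyl chain with the benzoate already attached and nothing left to erase. The precursor is simply this pair of free acids. The acetyl groups on the two phenolic oxygens make the benzene ring anodically inert and are removed last.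

Key step: step 3

Remark: the target has no stereocentre and no stereogenic double bond. It is achiral, so no step has to control configuration. 8-Hydroxyoctanoic acid and 10-methylundecanoic acid (the iso-C12:0 fatty acid) are taken as catalogue compounds.

Step 1
Reactants: 1 2,3-dihydroxybenzoic acid
Product: 2 2,3-diacetoxybenzoic acid
Conditions: Ac2O (excess), cat. H2SO4, 60 °C; then ice-water
Reagents that add atoms: acetic anhydride, CC(=O)OC(C)=O
Why: Acid-catalysed O-acetylation of both phenols (aspirin-type acetylation) should go to completion with excess anhydride, and the water quench hydrolyses any mixed carboxylic anhydride back to the free acid.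

Step 2
Reactants: 2 2,3-diacetoxybenzoic acid; 3 8-hydroxyoctanoic acid
Product: 5 8-[(2,3-diacetoxybenzoyl)oxy]octanoic acid, via 2,3-diacetoxybenzoyl chloride 4 (not isolated)
Conditions: (COCl)2, cat. DMF, CH2Cl2, 0 °C to rt, evaporate; then 3, pyridine (no DMAP), THF, 0 °C to rt; aqueous pyridine quench, dilute HCl work-up
Reagents that add atoms: oxalyl chloride, O=C(Cl)C(=O)Cl (supplies only the chlorine of 4)
Why: Acid chloride formation with oxalyl chloride/DMF followed by pyridine-mediated O-acylation (Einhorn acylation) of the primary alcohol of 3 should give the ester, because the preformed aroyl chloride is the only strong acylating agent present and any mixed anhydride formed at the free carboxyl group is hydrolysed back in the aqueous pyridine quench.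

Step 3
Reactants: 5 8-[(2,3-diacetoxybenzoyl)oxy]octanoic acid; 6 10-methylundecanoic acid
Product: 7 16-methylheptadecyl 2,3-diacetoxybenzoate
Conditions: 5 (1 equiv), 6 (3 equiv), Me4NOH·5H2O (substoichiometric), acetone, RVC/RVC, undivided cell, rapid alternating polarity (ca. 50 ms pulses), constant current, rt
Reagents that add atoms: none
Why: Mixed (crossed) Kolbe electrolysis: both carboxylates are oxidised by one electron at the anode, the acyloxy radicals lose CO2, and the 7-(aroyloxy)heptyl and 9-methyldecyl radicals, formed side by side in high local concentration at the electrode, combine to the C7–C8 bond while protons are reduced to H2 at the counter-electrode. The closest known reaction type is the Kolbe heterocoupling of a fatty acid with an ω-functionalised co-acid, used here in its waveform-controlled form (alternating polarity, carbon electrodes, acetone). No ring is closed and no stereocentre is formed. Radical rather than cation chemistry is secured because both radical carbons are unbranched primary CH2 groups without an α-heteroatom, so Hofer–Moest over-oxidation is disfavoured. Cross- versus homocoupling is only statistical and is biased by the excess of 6, and the two symmetrical homocoupling products differ so strongly in polarity from 7 that chromatography should remove them. Chemoselectivity at the electrode is secured by the substrate design: the two acetyl groups and the ester make the benzene ring electron-poor and mask the O–H hydrogen-atom donors, and in aprotic acetone under alternating polarity no basic layer builds up that could solvolyse the aryl acetates.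

Step 4
Reactants: 7 16-methylheptadecyl 2,3-diacetoxybenzoate
Product: 8 gentiside D (16-methylheptadecyl 2,3-dihydroxybenzoate)
Conditions: pyrrolidine (3 equiv), CH2Cl2, 0 °C to rt, Ar; 1 M HCl wash
Reagents that add atoms: none
Why: Chemoselective aminolysis of aryl esters: the two aryl acetates carry a good aryloxide leaving group and react with a secondary amine at or below room temperature, whereas the alkyl benzoate, hindered and then deactivated by the hydrogen-bonded ortho-hydroxyl group, should stay intact.

Compound list
1 | 2,3-dihydroxybenzoic acid | OC(=O)c1cccc(O)c1O | starting material
2 | 2,3-diacetoxybenzoic acid | CC(=O)Oc1cccc(C(=O)O)c1OC(C)=O | intermediate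
3 | 8-hydroxyoctanoic acid | OCCCCCCCC(=O)O | starting material
4 | 2,3-diacetoxybenzoyl chloride | CC(=O)Oc1cccc(C(=O)Cl)c1OC(C)=O | intermediate
5 | 8-[(2,3-diacetoxybenzoyl)oxy]octanoic acid | CC(=O)Oc1cccc(C(=O)OCCCCCCCC(=O)O)c1OC(C)=O | intermediate
6 | 10-methylundecanoic acid | CC(C)CCCCCCCCC(=O)O | starting material
7 | 16-methylheptadecyl 2,3-diacetoxybenzoate | CC(C)CCCCCCCCCCCCCCCOC(=O)c1cccc(OC(C)=O)c1OC(C)=O | intermediate
8 | gentiside D, 16-methylheptadecyl 2,3-dihydroxybenzoate (achiral) | CC(C)CCCCCCCCCCCCCCCOC(=O)c1cccc(O)c1O | target

Total step count: 4
Longest linear sequence: 4 (1 → 2 → 5 → 7 → 8)

Steps most likely to fail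

Step 3. Several processes may erode the step:
- homocoupling of each acid at the expense of the cross product
- over-oxidation of the radicals to cations
- loss of an acetyl group followed by anodic destruction of the unmasked ring
- fouling of the electrodes by waxy products

The fallback sets out from 5 and 6. Each acid is esterified with N-hydroxyphthalimide (DIC, CH2Cl2) to give the redox-active esters 1,3-dioxoisoindolin-2-yl 8-[(2,3-diacetoxybenzoyl)oxy]octanoate F1 and 1,3-dioxoisoindolin-2-yl 10-methylundecanoate F2. These are joined by nickel-electrocatalytic doubly decarboxylative cross-coupling (NiCl2·6H2O, terpyridine ligand, sacrificial metal anode, DMF, rt). The same C7–C8 bond is then made reductively at a nickel centre instead of by free radical–radical combination at an anode. The fallback comes back to the route at 7.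

Step 2. The free carboxyl group of the hydroxy acid may be activated through mixed-anhydride formation, which would lead to self-esterification (oligomerisation) instead of clean O-aroylation. The fallback sets out from 4, made from 2 as in step 2. Acylation of an excess of commercial octane-1,8-diol (pyridine, CH2Cl2, 0 °C) gives 8-hydroxyoctyl 2,3-diacetoxybenzoate F3. Its remaining primary alcohol is oxidised to the acid with TEMPO/PhI(OAc)2 in MeCN–H2O. The carboxyl group is thus created only after the ester bond exists. The fallback comes back to the route at 5.

Step 4. The amine may attack the benzoate carbonyl, or the liberated catechol may be oxidised by air under the basic conditions. The fallback sets out from 7. All three ester types are saponified (NaOH, aq. THF/MeOH, reflux) to give 16-methylheptadecan-1-ol F4. This is re-esterified with unprotected 1 under Mitsunobu conditions (PPh3, DIAD, THF, 0 °C to rt). There the alcohol is activated and only the far more acidic carboxyl group of 1, not its phenols, acts as the nucleophile. The fallback comes back to the route at 8.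

Further compounds
F1 | step 3 | 1,3-dioxoisoindolin-2-yl 8-[(2,3-diacetoxybenzoyl)oxy]octanoate | CC(=O)Oc1cccc(C(=O)OCCCCCCCC(=O)ON2C(=O)c3ccccc3C2=O)c1OC(C)=O
F2 | step 3 | 1,3-dioxoisoindolin-2-yl 10-methylundecanoate | CC(C)CCCCCCCCC(=O)ON1C(=O)c2ccccc2C1=O
F3 | step 2 | 8-hydroxyoctyl 2,3-diacetoxybenzoate | CC(=O)Oc1cccc(C(=O)OCCCCCCCCO)c1OC(C)=O
F4 | step 4 | 16-methylheptadecan-1-ol | CC(C)CCCCCCCCCCCCCCCO
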